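**Plan**
- Retrosynthetic cuts (cembrane numbering): C14–O (inversion), C1–C14 (14-membered ring), C1=C15 and O2–C16 (butenolide), C1–C2 (alkynylation), C5–C6 (vinylogous aldol), C6–C7 and C10–C11 (carboalumination, Negishi coupling).
- Forward order: the C11–C14 vinyl iodide and a C7–C10 alkylzinc are joined and extended to the C6 enal; C2–C5 and then C1 are added; the five-membered lactone ring is closed as a butenolide; the 14-membered carbocycle is closed last.
- Enabling feature: C17=C15–C1–C14(OH) is a homoallylic alcohol whose alkene is the exocyclic methylene of the γ-lactone ring (O–C2–C1–C15–C16). Moving that alkene into the ring (C1=C15) and placing bromide on C17 gives a 3-(bromomethyl)butenolide, an allylmetal precursor that bonds to a C14 aldehyde at C1.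
- Stereochemistry: C6 from a catalyst-controlled vinylogous Mukaiyama aldol; C2 from a catalyst-controlled alkynylation; C1 from C2 during ring closure; C14 from the chair transition state of the ring closure, then Mitsunobu inversion; E alkenes from two syn-carboaluminations and the vinylogous aldol.

Key step: step 18

Remark: cembrane numbering is used for all intermediates (C1 ring-fusion CH, C2 lactone O–CH, C6 CH–OAc, C14 CH–OH, C15/C16/C17 α-carbon/carbonyl/exocyclic CH2), and 1, 4, 12, 19 and 24 are taken as purchasable.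

**Route**

Step 1
Reactants: 1 tert-butyl(but-3-yn-1-yloxy)dimethylsilane
Product: 3 tert-butyl{[(3E)-4-iodo-3-methylbut-3-en-1-yl]oxy}dimethylsilane, via alkenylalane 2 (not isolated)
Conditions: Me3Al (3 equiv), Cp2ZrCl2 (25 mol%), CH2Cl2, 0 °C to rt; then I2, THF, −30 °C; aq. Na2S2O3/NaHCO3
Reagents that add atoms: trimethylaluminium C[Al](C)C; iodine II
Why: Zirconium-catalysed carboalumination (Negishi) adds CH3 and Al syn across the terminal alkyne with Al at the terminus, and iodinolysis of alkenylalane 2 with retention should give the E vinyl iodide carrying C11–C14 and the C20 methyl.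

Step 2
Reactants: 4 (4-bromobut-1-yn-1-yl)trimethylsilane; 3 tert-butyl{[(3E)-4-iodo-3-methylbut-3-en-1-yl]oxy}dimethylsilane
Product: 6 tert-butyldimethyl{[(3E)-3-methyl-8-(trimethylsilyl)oct-3-en-7-yn-1-yl]oxy}silane, via alkylzinc bromide 5 (not isolated)
Conditions: 4, Zn dust, LiCl, THF, 50 °C; then 3, Pd(PPh3)4 (5 mol%), THF, rt to 40 °C
Reagents that add atoms: none
Why: Zinc insertion into the primary bromide followed by Negishi sp3–sp2 cross-coupling joins C10 to C11 with retention of the E alkene geometry, the silyl group masking the alkyne C–H from the palladium catalyst.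

Step 3
Reactants: 6 tert-butyldimethyl{[(3E)-3-methyl-8-(trimethylsilyl)oct-3-en-7-yn-1-yl]oxy}silane
Product: 7 tert-butyldimethyl{[(3E)-3-methyloct-3-en-7-yn-1-yl]oxy}silane
Conditions: K2CO3 (cat.), MeOH, rt
Reagents that add atoms: none
Why: Carbonate-catalysed methanolysis cleaves only the alkynyl C–Si bond (protodesilylation), the primary silyl ether being inert to these conditions.

Step 4
Reactants: 7 tert-butyldimethyl{[(3E)-3-methyloct-3-en-7-yn-1-yl]oxy}silane
Product: 10 (2E,6E)-9-{[tert-butyl(dimethyl)silyl]oxy}-3,7-dimethylnona-2,6-dien-1-ol, via alkenylalane 8 (not isolated), via lithium alkenylalanate 9 (not isolated)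
Conditions: Me3Al (2.5 equiv), Cp2ZrCl2 (25 mol%), CH2Cl2, rt; solvent switch to hexane/THF, n-BuLi, −78 to 0 °C; (CH2O)n, rt
Reagents that add atoms: trimethylaluminium C[Al](C)C; formaldehyde (as paraformaldehyde) C=O
Why: A second syn carboalumination sets the E C7=C8 alkene with the C19 methyl, and conversion of alkenylalane 8 into the more nucleophilic alanate 9 allows capture of formaldehyde with retention to give the allylic alcohol (C6).

Step 5
Reactants: 10 (2E,6E)-9-{[tert-butyl(dimethyl)silyl]oxy}-3,7-dimethylnona-2,6-dien-1-ol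
Product: 11 (2E,6E)-9-{[tert-butyl(dimethyl)silyl]oxy}-3,7-dimethylnona-2,6-dienal
Conditions: MnO2, CH2Cl2, rt
Reagents that add atoms: none
Why: MnO2 oxidises only the allylic alcohol to the enal (allylic oxidation) without E/Z isomerisation or over-oxidation.

Step 6
Reactants: 12 ethyl 3-methylbut-2-enoate
Product: 14 tert-butyl[(1-ethoxy-3-methylbuta-1,3-dien-1-yl)oxy]dimethylsilane, via lithium dienolate 13 (not isolated)
Conditions: LiN(iPr)2, THF/DMPU, −78 °C; TBSCl, −78 °C to rt
Reagents that add atoms: tert-butylchlorodimethylsilane CC(C)(C)[Si](C)(C)Cl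
Why: Kinetic γ-deprotonation of the senecioate and O-silylation of the lithium dienolate give the silyl dienolate needed as the nucleophile of a vinylogous Mukaiyama aldol reaction.

Step 7
Reactants: 11 (2E,6E)-9-{[tert-butyl(dimethyl)silyl]oxy}-3,7-dimethylnona-2,6-dienal; 14 tert-butyl[(1-ethoxy-3-methylbuta-1,3-dien-1-yl)oxy]dimethylsilane
Product: 15 ethyl (2E,5S,6E,10E)-13-{[tert-butyl(dimethyl)silyl]oxy}-5-hydroxy-3,7,11-trimethyltrideca-2,6,10-trienoate
Conditions: SiCl4 (1.1 equiv), pentamethylene-linked bis(2,2'-diamino-1,1'-binaphthyl) phosphoramide (antipode giving Si-face attack, 2 mol%), iPr2NEt (10 mol%), CH2Cl2, −78 °C; aq. NaHCO3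
Reagents that add atoms: none
Why: In this catalytic enantioselective vinylogous Mukaiyama aldol reaction the chiral phosphoramide-bound chlorosilyl cation activates the enal and the dienolate attacks through its terminal CH2 (γ-selective, open transition state) on the Si face, which should set C6 as S under catalyst control and give the E-configured C3=C4 enoate.

Step 8
Reactants: 15 ethyl (2E,5S,6E,10E)-13-{[tert-butyl(dimethyl)silyl]oxy}-5-hydroxy-3,7,11-trimethyltrideca-2,6,10-trienoate
Product: 16 (2E,5S,6E,10E)-13-{[tert-butyl(dimethyl)silyl]oxy}-3,7,11-trimethyltrideca-2,6,10-triene-1,5-diol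
Conditions: iBu2AlH (3.5 equiv), CH2Cl2, −78 °C; aq. KNaC4H4O6
Reagents that add atoms: none
Why: iBu2AlH reduces the α,β-unsaturated ester in the 1,2-sense to the allylic alcohol (ester reduction) while the silyl ether and the alkenes are untouched.

Step 9
Reactants: 16 (2E,5S,6E,10E)-13-{[tert-butyl(dimethyl)silyl]oxy}-3,7,11-trimethyltrideca-2,6,10-triene-1,5-diol
Product: 17 (2E,5S,6E,10E)-13-{[tert-butyl(dimethyl)silyl]oxy}-5-hydroxy-3,7,11-trimethyltrideca-2,6,10-trienal
Conditions: TEMPO (10 mol%), PhI(OAc)2, CH2Cl2, rt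
Reagents that add atoms: none
Why: The oxoammonium species of the TEMPO/PhI(OAc)2 oxidation discriminates sterically between the primary and the secondary allylic alcohol, so only C2 should be oxidised to the E enal and the C6 carbinol keeps its configuration.

Step 10
Reactants: 17 (2E,5S,6E,10E)-13-{[tert-butyl(dimethyl)silyl]oxy}-5-hydroxy-3,7,11-trimethyltrideca-2,6,10-trienal
Product: 18 (2E,5S,6E,10E)-13-{[tert-butyl(dimethyl)silyl]oxy}-3,7,11-trimethyl-1-oxotrideca-2,6,10-trien-5-yl acetate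
Conditions: Ac2O, pyridine, DMAP (cat.), CH2Cl2, 0 °C
Reagents that add atoms: acetic anhydride CC(=O)OC(C)=O
Why: Acetylation under mild amine catalysis installs the C6 acetate of the target at the last stage at which C6 bears the only free hydroxyl, with no bond to the stereocentre broken.

Step 11
Reactants: 18 (2E,5S,6E,10E)-13-{[tert-butyl(dimethyl)silyl]oxy}-3,7,11-trimethyl-1-oxotrideca-2,6,10-trien-5-yl acetate; 19 ethynyltrimethylsilane
Product: 21 (3S,4E,7S,8E,12E)-15-{[tert-butyl(dimethyl)silyl]oxy}-3-hydroxy-5,9,13-trimethyl-1-(trimethylsilyl)pentadeca-4,8,12-trien-1-yn-7-yl acetate, via alkynylzinc 20 (not isolated)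
Conditions: 19 (3 equiv), Me2Zn (3 equiv), ProPhenol ligand (antipode giving Re-face attack, 20 mol%), Ph3P=O (40 mol%), toluene, 0 °C
Reagents that add atoms: none
Why: In the ProPhenol–zinc catalysed alkynylation the dinuclear zinc complex binds the enal and the zinc acetylide 20 and delivers the alkynyl group to the Re face, which should set C2 as S under catalyst control independent of the remote C6 centre.

Step 12
Reactants: 21 (3S,4E,7S,8E,12E)-15-{[tert-butyl(dimethyl)silyl]oxy}-3-hydroxy-5,9,13-trimethyl-1-(trimethylsilyl)pentadeca-4,8,12-trien-1-yn-7-yl acetate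
Product: 22 (3S,4E,7S,8E,12E)-15-{[tert-butyl(dimethyl)silyl]oxy}-3-hydroxy-5,9,13-trimethylpentadeca-4,8,12-trien-1-yn-7-yl acetate
Conditions: AgNO3 (10 mol%), acetone/H2O, rt
Reagents that add atoms: none
Why: Silver-catalysed protodesilylation removes the alkynyl silyl group under neutral aqueous conditions that spare the acetate and the silyl ether.

Step 13
Reactants: 22 (3S,4E,7S,8E,12E)-15-{[tert-butyl(dimethyl)silyl]oxy}-3-hydroxy-5,9,13-trimethylpentadeca-4,8,12-trien-1-yn-7-yl acetate
Product: 23 (3R,4E,7S,8E,12E)-15-{[tert-butyl(dimethyl)silyl]oxy}-3-hydroxy-5,9,13-trimethylpentadeca-1,4,8,12-tetraen-7-yl acetate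
Conditions: H2 (1 atm), Pd/CaCO3 poisoned with Pb(OAc)2 (Lindlar catalyst), quinoline, EtOAc, rt
Reagents that add atoms: none
Why: Lindlar semi-hydrogenation reduces the terminal alkyne to the vinyl group needed for metathesis and stops there, the trisubstituted alkenes being inert (the descriptor at C2 changes to R only through the priority rules).

Step 14
Reactants: 23 (3R,4E,7S,8E,12E)-15-{[tert-butyl(dimethyl)silyl]oxy}-3-hydroxy-5,9,13-trimethylpentadeca-1,4,8,12-tetraen-7-yl acetate; 24 2-(bromomethyl)prop-2-enoic acid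
Product: 25 (3R,4E,7S,8E,12E)-7-(acetyloxy)-15-{[tert-butyl(dimethyl)silyl]oxy}-5,9,13-trimethylpentadeca-1,4,8,12-tetraen-3-yl 2-(bromomethyl)prop-2-enoate
Conditions: 24 (1.3 equiv), N,N'-diisopropylcarbodiimide (1.3 equiv), DMAP (5 mol%), CH2Cl2, −10 to 0 °C
Reagents that add atoms: none
Why: Carbodiimide (Steglich) esterification acylates the C2 hydroxyl with retention and brings in C15, C16 and the C17 bromide in one piece.

Step 15
Reactants: 25 (3R,4E,7S,8E,12E)-7-(acetyloxy)-15-{[tert-butyl(dimethyl)silyl]oxy}-5,9,13-trimethylpentadeca-1,4,8,12-tetraen-3-yl 2-(bromomethyl)prop-2-enoate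
Product: 26 (1E,4S,5E,9E)-1-[(2S)-4-(bromomethyl)-5-oxo-2,5-dihydrofuran-2-yl]-12-{[tert-butyl(dimethyl)silyl]oxy}-2,6,10-trimethyldodeca-1,5,9-trien-4-yl acetate
Conditions: (H2IMes)Cl2Ru(=CH-C6H4-2-OiPr) (second-generation Hoveyda–Grubbs catalyst, 10 mol%), 1,4-benzoquinone (20 mol%), toluene (5 mM), 80 °C
Reagents that add atoms: none
Why: In this ring-closing metathesis the ruthenium carbene forms at the monosubstituted vinyl group and closes onto the acrylate alkene to give the five-membered butenolide (C1=C15) with loss of ethene, the trisubstituted alkenes being too hindered to compete and the neutral medium leaving the acidic C2–H untouched.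

Step 16
Reactants: 26 (1E,4S,5E,9E)-1-[(2S)-4-(bromomethyl)-5-oxo-2,5-dihydrofuran-2-yl]-12-{[tert-butyl(dimethyl)silyl]oxy}-2,6,10-trimethyldodeca-1,5,9-trien-4-yl acetate
Product: 27 (1E,4S,5E,9E)-1-[(2S)-4-(bromomethyl)-5-oxo-2,5-dihydrofuran-2-yl]-12-hydroxy-2,6,10-trimethyldodeca-1,5,9-trien-4-yl acetate
Conditions: 48% aq. HF, MeCN, 0 °C
Reagents that add atoms: none
Why: Acidic fluoride cleaves the primary silyl ether (desilylation) without touching the acetate, the butenolide or the allylic bromide, which a basic fluoride source would attack.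

Step 17
Reactants: 27 (1E,4S,5E,9E)-1-[(2S)-4-(bromomethyl)-5-oxo-2,5-dihydrofuran-2-yl]-12-hydroxy-2,6,10-trimethyldodeca-1,5,9-trien-4-yl acetate
Product: 28 (1E,4S,5E,9E)-1-[(2S)-4-(bromomethyl)-5-oxo-2,5-dihydrofuran-2-yl]-2,6,10-trimethyl-12-oxododeca-1,5,9-trien-4-yl acetate
Conditions: Dess–Martin periodinane, NaHCO3, CH2Cl2, 0 °C
Reagents that add atoms: none
Why: Buffered Dess–Martin oxidation gives the β,γ-unsaturated aldehyde without migration of the C11=C12 alkene into conjugation, and the crude aldehyde is used at once.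

Step 18
Reactants: 28 (1E,4S,5E,9E)-1-[(2S)-4-(bromomethyl)-5-oxo-2,5-dihydrofuran-2-yl]-2,6,10-trimethyl-12-oxododeca-1,5,9-trien-4-yl acetate
Product: 30 (1S,2S,3E,6S,7E,11E,14R)-6-acetoxy-14-hydroxycembra-3,7,11,15(17)-tetraen-16,2-olide (14-epi-kericembrenolide D), via allylchromium dichloride 29 (not isolated)
Conditions: CrCl2 (10 equiv), 4 Å MS, THF (2 mM, 28 added by syringe pump), rt; cold neutral aqueous work-up
Reagents that add atoms: none
Why: CrCl2 reduces the C17–Br bond in two one-electron steps to the σ-allylchromium 29 (trivalent chromium on the exocyclic CH2), which adds to the C14 aldehyde through a closed six-membered chair transition state with allylic transposition, so that C1 of the butenolide bonds to C14 and the C1=C15 alkene moves to C15=C17, unveiling the α-methylene-γ-butyrolactone in the same event. The closest known reaction type is the Nozaki–Hiyama–Kishi (chromium Barbier) allylation of aldehydes by 3-(bromomethyl)furan-2(5H)-ones, together with chromium-mediated allyl bromide–aldehyde macrocyclisations used for cembranoids. The 14-membered carbocycle closes 14-exo-trig at the aldehyde carbonyl, helped by high dilution and by the three E trisubstituted alkenes that limit the conformational space of the chain. C1 is controlled by the C2 stereocentre: the aldehyde bonds to the face of the planar lactone-embedded allyl unit opposite the C2 alkenyl substituent, which gives the trans-fused lactone (1S). C14 is controlled by the chair: the lactone ring locks the allyl unit in the E-type geometry (C2 trans to the CH2Cr group) and the C13 chain takes the equatorial position, which gives the anti (1S,14R) adduct, the C14 epimer of the target, and this is why an inversion follows in step 19. The step needs bond formation at C1 and not at C17 (secured by the cyclic transition state of the primary allylchromium), 1,2-trans facial selectivity (secured by C2), and survival of the β,γ-unsaturated aldehyde, the allylic acetate and the lactone (secured by the neutral, base-free medium and a work-up that gives the chromium alkoxide no time to translactonise).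

Step 19
Reactants: 30 (1S,2S,3E,6S,7E,11E,14R)-6-acetoxy-14-hydroxycembra-3,7,11,15(17)-tetraen-16,2-olide
Product: 31 (1S,2S,3E,6S,7E,11E,14S)-6-acetoxy-14-(formyloxy)cembra-3,7,11,15(17)-tetraen-16,2-olide
Conditions: HCO2H, PPh3, diisopropyl azodicarboxylate, THF, 0 °C to rt
Reagents that add atoms: formic acid O=CO
Why: In the Mitsunobu reaction formate displaces the oxyphosphonium derivative of the C14 hydroxyl with SN2 inversion, which should turn 14R into the 14S configuration of the target, formic acid being chosen so that the new ester can later be removed beside the acetate.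

Step 20
Reactants: 31 (1S,2S,3E,6S,7E,11E,14S)-6-acetoxy-14-(formyloxy)cembra-3,7,11,15(17)-tetraen-16,2-olide
Product: 32 kericembrenolide D, (1S,2S,3E,6S,7E,11E,14S)-6-acetoxy-14-hydroxycembra-3,7,11,15(17)-tetraen-16,2-olide
Conditions: KHCO3 (cat.), MeOH, 0 °C
Reagents that add atoms: none
Why: Bicarbonate-catalysed methanolysis (transesterification) cleaves the formate far faster than the acetate or the lactone and is too mild to add methanol to the α-methylene lactone or to move the lactone to O14.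

**Compound list**

1 | tert-butyl(but-3-yn-1-yloxy)dimethylsilane | C#CCCO[Si](C)(C)C(C)(C)C | starting material
2 | [(1E)-4-{[tert-butyl(dimethyl)silyl]oxy}-2-methylbut-1-en-1-yl]dimethylalane | C[Al](C)/C=C(\C)CCO[Si](C)(C)C(C)(C)C | intermediate
3 | tert-butyl{[(3E)-4-iodo-3-methylbut-3-en-1-yl]oxy}dimethylsilane | I/C=C(\C)CCO[Si](C)(C)C(C)(C)C | intermediate
4 | (4-bromobut-1-yn-1-yl)trimethylsilane | C[Si](C)(C)C#CCCBr | starting material
5 | bromo[4-(trimethylsilyl)but-3-yn-1-yl]zinc | C[Si](C)(C)C#CCC[Zn]Br | intermediate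
6 | tert-butyldimethyl{[(3E)-3-methyl-8-(trimethylsilyl)oct-3-en-7-yn-1-yl]oxy}silane | C[Si](C)(C)C#CCC/C=C(\C)CCO[Si](C)(C)C(C)(C)C | intermediate
7 | tert-butyldimethyl{[(3E)-3-methyloct-3-en-7-yn-1-yl]oxy}silane | C#CCC/C=C(\C)CCO[Si](C)(C)C(C)(C)C | intermediate
8 | [(1E,5E)-8-{[tert-butyl(dimethyl)silyl]oxy}-2,6-dimethylocta-1,5-dien-1-yl]dimethylalane | C[Al](C)/C=C(\C)CC/C=C(\C)CCO[Si](C)(C)C(C)(C)C | intermediate
9 | lithium butyl[(1E,5E)-8-{[tert-butyl(dimethyl)silyl]oxy}-2,6-dimethylocta-1,5-dien-1-yl]dimethylalanate | [Li+].CCCC[Al-](C)(C)/C=C(\C)CC/C=C(\C)CCO[Si](C)(C)C(C)(C)C | intermediate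
10 | (2E,6E)-9-{[tert-butyl(dimethyl)silyl]oxy}-3,7-dimethylnona-2,6-dien-1-ol | OC/C=C(\C)CC/C=C(\C)CCO[Si](C)(C)C(C)(C)C | intermediate
11 | (2E,6E)-9-{[tert-butyl(dimethyl)silyl]oxy}-3,7-dimethylnona-2,6-dienal | O=C/C=C(\C)CC/C=C(\C)CCO[Si](C)(C)C(C)(C)C | intermediate
12 | ethyl 3-methylbut-2-enoate | CCOC(=O)C=C(C)C | starting material
13 | lithium 1-ethoxy-3-methylbuta-1,3-dien-1-olate | [Li+].[O-]C(OCC)=CC(C)=C | intermediate
14 | tert-butyl[(1-ethoxy-3-methylbuta-1,3-dien-1-yl)oxy]dimethylsilane (ketene acetal geometry not controlled, used as formed) | C=C(C)C=C(OCC)O[Si](C)(C)C(C)(C)C | intermediate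
15 | ethyl (2E,5S,6E,10E)-13-{[tert-butyl(dimethyl)silyl]oxy}-5-hydroxy-3,7,11-trimethyltrideca-2,6,10-trienoate | CCOC(=O)/C=C(\C)C[C@H](O)/C=C(\C)CC/C=C(\C)CCO[Si](C)(C)C(C)(C)C | intermediate
16 | (2E,5S,6E,10E)-13-{[tert-butyl(dimethyl)silyl]oxy}-3,7,11-trimethyltrideca-2,6,10-triene-1,5-diol | OC/C=C(\C)C[C@H](O)/C=C(\C)CC/C=C(\C)CCO[Si](C)(C)C(C)(C)C | intermediate
17 | (2E,5S,6E,10E)-13-{[tert-butyl(dimethyl)silyl]oxy}-5-hydroxy-3,7,11-trimethyltrideca-2,6,10-trienal | O=C/C=C(\C)C[C@H](O)/C=C(\C)CC/C=C(\C)CCO[Si](C)(C)C(C)(C)C | intermediate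
18 | (2E,5S,6E,10E)-13-{[tert-butyl(dimethyl)silyl]oxy}-3,7,11-trimethyl-1-oxotrideca-2,6,10-trien-5-yl acetate | O=C/C=C(\C)C[C@H](OC(C)=O)/C=C(\C)CC/C=C(\C)CCO[Si](C)(C)C(C)(C)C | intermediate
19 | ethynyltrimethylsilane | C#C[Si](C)(C)C | starting material
20 | methyl[(trimethylsilyl)ethynyl]zinc | C[Zn]C#C[Si](C)(C)C | intermediate
21 | (3S,4E,7S,8E,12E)-15-{[tert-butyl(dimethyl)silyl]oxy}-3-hydroxy-5,9,13-trimethyl-1-(trimethylsilyl)pentadeca-4,8,12-trien-1-yn-7-yl acetate | C[Si](C)(C)C#C[C@@H](O)/C=C(\C)C[C@H](OC(C)=O)/C=C(\C)CC/C=C(\C)CCO[Si](C)(C)C(C)(C)C | intermediate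
22 | (3S,4E,7S,8E,12E)-15-{[tert-butyl(dimethyl)silyl]oxy}-3-hydroxy-5,9,13-trimethylpentadeca-4,8,12-trien-1-yn-7-yl acetate | C#C[C@@H](O)/C=C(\C)C[C@H](OC(C)=O)/C=C(\C)CC/C=C(\C)CCO[Si](C)(C)C(C)(C)C | intermediate
23 | (3R,4E,7S,8E,12E)-15-{[tert-butyl(dimethyl)silyl]oxy}-3-hydroxy-5,9,13-trimethylpentadeca-1,4,8,12-tetraen-7-yl acetate | C=C[C@@H](O)/C=C(\C)C[C@H](OC(C)=O)/C=C(\C)CC/C=C(\C)CCO[Si](C)(C)C(C)(C)C | intermediate
24 | 2-(bromomethyl)prop-2-enoic acid | C=C(CBr)C(=O)O | starting material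
25 | (3R,4E,7S,8E,12E)-7-(acetyloxy)-15-{[tert-butyl(dimethyl)silyl]oxy}-5,9,13-trimethylpentadeca-1,4,8,12-tetraen-3-yl 2-(bromomethyl)prop-2-enoate | C=C[C@@H](OC(=O)C(=C)CBr)/C=C(\C)C[C@H](OC(C)=O)/C=C(\C)CC/C=C(\C)CCO[Si](C)(C)C(C)(C)C | intermediate
26 | (1E,4S,5E,9E)-1-[(2S)-4-(bromomethyl)-5-oxo-2,5-dihydrofuran-2-yl]-12-{[tert-butyl(dimethyl)silyl]oxy}-2,6,10-trimethyldodeca-1,5,9-trien-4-yl acetate | BrCC1=C[C@H](/C=C(\C)C[C@H](OC(C)=O)/C=C(\C)CC/C=C(\C)CCO[Si](C)(C)C(C)(C)C)OC1=O | intermediate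
27 | (1E,4S,5E,9E)-1-[(2S)-4-(bromomethyl)-5-oxo-2,5-dihydrofuran-2-yl]-12-hydroxy-2,6,10-trimethyldodeca-1,5,9-trien-4-yl acetate | BrCC1=C[C@H](/C=C(\C)C[C@H](OC(C)=O)/C=C(\C)CC/C=C(\C)CCO)OC1=O | intermediate
28 | (1E,4S,5E,9E)-1-[(2S)-4-(bromomethyl)-5-oxo-2,5-dihydrofuran-2-yl]-2,6,10-trimethyl-12-oxododeca-1,5,9-trien-4-yl acetate | BrCC1=C[C@H](/C=C(\C)C[C@H](OC(C)=O)/C=C(\C)CC/C=C(\C)CC=O)OC1=O | intermediate
29 | allylchromium dichloride of 28 (Cr on C17; solvent ligands omitted) | Cl[Cr](Cl)CC1=C[C@H](/C=C(\C)C[C@H](OC(C)=O)/C=C(\C)CC/C=C(\C)CC=O)OC1=O | intermediate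
30 | (1S,2S,3E,6S,7E,11E,14R)-6-acetoxy-14-hydroxycembra-3,7,11,15(17)-tetraen-16,2-olide (14-epi-kericembrenolide D) | C=C1C(=O)O[C@H]2/C=C(\C)C[C@H](OC(C)=O)/C=C(\C)CC/C=C(\C)C[C@@H](O)[C@H]12 | intermediate
31 | (1S,2S,3E,6S,7E,11E,14S)-6-acetoxy-14-(formyloxy)cembra-3,7,11,15(17)-tetraen-16,2-olide | C=C1C(=O)O[C@H]2/C=C(\C)C[C@H](OC(C)=O)/C=C(\C)CC/C=C(\C)C[C@H](OC=O)[C@H]12 | intermediate
32 | kericembrenolide D; (3aS,4S,6E,10E,12S,14E,15aS)-4-hydroxy-6,10,14-trimethyl-3-methylidene-2-oxo-2,3,3a,4,5,8,9,12,13,15a-decahydrocyclotetradeca[b]furan-12-yl acetate | C=C1C(=O)O[C@H]2/C=C(\C)C[C@H](OC(C)=O)/C=C(\C)CC/C=C(\C)C[C@H](O)[C@H]12 | target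

**Count and risks**

Total steps: 20. Longest linear sequence: 19 (steps 1–5 and 7–20; step 6 prepares the dienolate on a side branch).

Steps most likely to fail:

1. Step 18 (ring closure). Intermolecular coupling or simple reduction of the allylchromium may outrun cyclisation. The aldehyde may bond to the face of the allyl unit syn to the C2 chain, giving the cis-fused lactone. The chromium alkoxide may translactonise to O14. Fallback: a closed-shell allylboration replaces the reductive Barbier process. It sets out from 27. Pd2(dba)3-catalysed borylation of the allylic bromide with B2pin2 (toluene, rt) should give the hydroxy allylboronate F1, with boron on C17; the C6 allylic acetate should ionise far more slowly than the activated bromide. Buffered Dess–Martin oxidation at high dilution gives the aldehyde allylboronate F2. F2 is not isolated but warmed in toluene (2 mM, 60–80 °C), so that intramolecular allylboration closes the ring through the same chair with no reductant present. Hydrolytic work-up returns the route at 30, and steps 19 and 20 follow unchanged.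

2. Step 19 (inversion at C14). The hindered oxyphosphonium may eliminate toward C13=C14 or C1=C14, or be captured by the lactone carbonyl, instead of undergoing SN2 substitution. Fallback: the centre is reset by hydride delivery and not by displacement. From 30, Dess–Martin periodinane at 0 °C gives the 14-ketone F3. F3 is reduced at once at −78 °C with catecholborane and the Corey–Bakshi–Shibata oxazaborolidine antipode that delivers hydride to the face giving 14S. The low temperature is meant to keep C1–H from epimerising and the exocyclic alkene from moving into the ring. This comes back at the target 32 and bypasses 31 and step 20.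

3. Step 15 (butenolide by metathesis). The ruthenium carbene may engage the electron-poor 1,1-disubstituted acrylate too slowly, so that catalyst decay, ionisation or allylic transposition of the bis-allylic ester, or alkene migration take over. Fallback: the butenolide is built by carbonylation and C17 is carried as an ether. It sets out from 17.
   - Et3SiCl/imidazole gives the triethylsilyl ether F4.
   - The same ProPhenol/Me2Zn alkynylation, now with 1-methoxy-4-[(prop-2-yn-1-yloxy)methyl]benzene, gives the propargylic alcohol F5.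
   - Hydroxyl-directed trans-hydroalumination with NaAlH2(OCH2CH2OMe)2 and quenching with I2 gives the (Z)-vinyl iodide F6, with iodine on C15.
   - PdCl2(PPh3)2-catalysed carbonylative lactonisation (CO 1 atm, K2CO3, THF, rt) gives the butenolide F7.
   - Pyridinium p-toluenesulfonate in MeOH at 0 °C removes the secondary triethylsilyl group to give the alcohol F8.
   - Ac2O/pyridine gives the acetate F9.
   - DDQ in wet CH2Cl2 frees the hydroxymethyl butenolide F10.
   - CBr4/PPh3 converts F10 into 26, where the route resumes at step 16.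

Further compounds
F1 | step 18 | (1E,4S,5E,9E)-12-hydroxy-2,6,10-trimethyl-1-{(2S)-5-oxo-4-[(4,4,5,5-tetramethyl-1,3,2-dioxaborolan-2-yl)methyl]-2,5-dihydrofuran-2-yl}dodeca-1,5,9-trien-4-yl acetate | CC1(C)OB(CC2=C[C@H](/C=C(\C)C[C@H](OC(C)=O)/C=C(\C)CC/C=C(\C)CCO)OC2=O)OC1(C)C
F2 | step 18 | (1E,4S,5E,9E)-2,6,10-trimethyl-12-oxo-1-{(2S)-5-oxo-4-[(4,4,5,5-tetramethyl-1,3,2-dioxaborolan-2-yl)methyl]-2,5-dihydrofuran-2-yl}dodeca-1,5,9-trien-4-yl acetate | CC1(C)OB(CC2=C[C@H](/C=C(\C)C[C@H](OC(C)=O)/C=C(\C)CC/C=C(\C)CC=O)OC2=O)OC1(C)C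
F3 | step 19 | (1R,2S,3E,6S,7E,11E)-6-acetoxy-14-oxocembra-3,7,11,15(17)-tetraen-16,2-olide | C=C1C(=O)O[C@H]2/C=C(\C)C[C@H](OC(C)=O)/C=C(\C)CC/C=C(\C)CC(=O)[C@H]12
F4 | step 15 | (2E,5S,6E,10E)-13-{[tert-butyl(dimethyl)silyl]oxy}-3,7,11-trimethyl-5-[(triethylsilyl)oxy]trideca-2,6,10-trienal | O=C/C=C(\C)C[C@H](O[Si](CC)(CC)CC)/C=C(\C)CC/C=C(\C)CCO[Si](C)(C)C(C)(C)C
F5 | step 15 | (4S,5E,8S,9E,13E)-16-{[tert-butyl(dimethyl)silyl]oxy}-1-[(4-methoxybenzyl)oxy]-6,10,14-trimethyl-8-[(triethylsilyl)oxy]hexadeca-5,9,13-trien-2-yn-4-ol | COc1ccc(COCC#C[C@@H](O)/C=C(\C)C[C@H](O[Si](CC)(CC)CC)/C=C(\C)CC/C=C(\C)CCO[Si](C)(C)C(C)(C)C)cc1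
F6 | step 15 | (2Z,4S,5E,8S,9E,13E)-16-{[tert-butyl(dimethyl)silyl]oxy}-2-iodo-1-[(4-methoxybenzyl)oxy]-6,10,14-trimethyl-8-[(triethylsilyl)oxy]hexadeca-2,5,9,13-tetraen-4-ol | COc1ccc(COC/C(I)=C/[C@@H](O)/C=C(\C)C[C@H](O[Si](CC)(CC)CC)/C=C(\C)CC/C=C(\C)CCO[Si](C)(C)C(C)(C)C)cc1
F7 | step 15 | (5S)-5-[(1E,4S,5E,9E)-12-{[tert-butyl(dimethyl)silyl]oxy}-2,6,10-trimethyl-4-[(triethylsilyl)oxy]dodeca-1,5,9-trien-1-yl]-3-{[(4-methoxybenzyl)oxy]methyl}furan-2(5H)-one | COc1ccc(COCC2=C[C@H](/C=C(\C)C[C@H](O[Si](CC)(CC)CC)/C=C(\C)CC/C=C(\C)CCO[Si](C)(C)C(C)(C)C)OC2=O)cc1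
F8 | step 15 | (5S)-5-[(1E,4S,5E,9E)-12-{[tert-butyl(dimethyl)silyl]oxy}-4-hydroxy-2,6,10-trimethyldodeca-1,5,9-trien-1-yl]-3-{[(4-methoxybenzyl)oxy]methyl}furan-2(5H)-one | COc1ccc(COCC2=C[C@H](/C=C(\C)C[C@H](O)/C=C(\C)CC/C=C(\C)CCO[Si](C)(C)C(C)(C)C)OC2=O)cc1
F9 | step 15 | (1E,4S,5E,9E)-12-{[tert-butyl(dimethyl)silyl]oxy}-1-[(2S)-4-{[(4-methoxybenzyl)oxy]methyl}-5-oxo-2,5-dihydrofuran-2-yl]-2,6,10-trimethyldodeca-1,5,9-trien-4-yl acetate | COc1ccc(COCC2=C[C@H](/C=C(\C)C[C@H](OC(C)=O)/C=C(\C)CC/C=C(\C)CCO[Si](C)(C)C(C)(C)C)OC2=O)cc1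
F10 | step 15 | (1E,4S,5E,9E)-12-{[tert-butyl(dimethyl)silyl]oxy}-1-[(2S)-4-(hydroxymethyl)-5-oxo-2,5-dihydrofuran-2-yl]-2,6,10-trimethyldodeca-1,5,9-trien-4-yl acetate | OCC1=C[C@H](/C=C(\C)C[C@H](OC(C)=O)/C=C(\C)CC/C=C(\C)CCO[Si](C)(C)C(C)(C)C)OC1=O
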